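The earlier runs and the new flask come from a simulation on assumed constants; noise was put on by code.

A small charge of starting material, 0.31 M in the cedar run, made me ask where the reagent goes: the product at the last reading accounts for 0.186 M of 0.552 M reagent.

| setting | cedar | alder | larch | east | north-west |
|---|---|---|---|---|---|
| starting material | 0.31 M | 0.69 M | 0.46 M | 0.46 M | 0.46 M |
| reagent | 0.552 M | 0.552 M | 0.83 M | 0.552 M | 0.552 M |
| temperature | 125 °C | 158 °C | 125 °C |  |  |
| remark | run made earlier | run made earlier | run made earlier | at 110 °C throughout | at 110 °C until 50 min, from then on at 170 °C |
| time |  |  |  | 2.5 h | 2.5 h |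

| run | time / min | product / % |
|---|---|---|
| cedar | 12.0 | 30 |
| cedar | 30.0 | 45 |
| cedar | 60.0 | 57 |
| cedar | 80.0 | 60 |
| alder | 2.50 | 34 |
| alder | 6.00 | 44 |
| alder | 12.0 | 51 |
| alder | 15.0 | 50 |
| larch | 25.0 | 57 |
| larch | 40.0 | 62 |
| larch | 80.0 | 72 |

(readings scatter by 1.5 percentage points)

1. the flask that ends with the higher amount of product, in percent of the starting material charged, or "neither" when 2 percentage points or less lies between them (east / north-west / neither)
2. final product, as a percentage of the starting material charged, in east
3. final product, as a percentage of the starting material charged, in north-west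

- what was read earlier has a scatter of 1.5 percentage points, one standard deviation

I supposed one mole of reagent per mole of product and counted the reagent not found in product as wasted, 0.366 M in cedar if its reagent had gone by the last reading. I replaced the falling starting material by its mean, Ā, here 0.217 M. Then σ, the selectivity factor, is the moles of reagent going to product per mole wasted, divided by Ā. Cedar read 2.34 M⁻¹. Alder, whose last readings stood flat, gave 0.345 M product, 0.207 M wasted and Ā of 0.517 M, so σ read 3.22 M⁻¹. A straight line in ln σ against temperature gave σ at 110 °C, 2.03 M⁻¹, and at 170 °C, 3.62 M⁻¹.

With the reagent used up, the fraction X converted is (B₀/A₀)/(1 + 1/(σĀ)), where B₀ and A₀ are the charges of reagent and starting material. Taking half of the charge as reacted gave 49.4% at 110 °C and 66.6% at 170 °C. Putting that hot figure back into Ā lowered it to 63.1%.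

The weak link was whether the reagent is used up in time. Cedar at 60.0 min read 95.0% of its last reading and alder at 6.00 min read 88.0% of its last, so I took those two times as roughly equal progress, and on a like line in temperature east's 2.5 h counted as 52.7 min of cedar time, close to cedar's third reading. I therefore scaled east by that reading's share of the last, to 46.9%. North-west's hot stretch counted as 2310 min of cedar time, far beyond cedar's last reading, so I counted its reagent as used up. As a plain guess I gave its cold start and hot finish equal weight, took the mean of the cold and hot figures, 56.2%, and called north-west ahead.

The forecast gave 59% for east, 57% for north-west and neither, holding that “reagent decay has the higher activation energy”, whereas my σ rose with heat.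

East gave 47.5% and north-west 69.7%, so north-west ended higher.

    starting material + reagent → product, rate k1*[starting material]*[reagent]^1.5 (k = 5.70 × 10⁻⁴ M⁻¹·⁵ s⁻¹, Ea = 88.0 kJ mol⁻¹)
    2 reagent → homo dimer (k = 1.70 × 10⁻⁴ M⁻¹ s⁻¹, Ea = 74.0 kJ mol⁻¹)
    (constants at 110 °C)

At the end east still held 22% of its reagent and north-west 0.70%. The carried σ of 2.03 M⁻¹, put to use on the neighbour of east charged with 0.18 M of starting material, at a mean Ā of 0.130 M, gave 0.264 mole of product per mole of reagent wasted. With 56.1% product and 31% of its reagent left, that neighbour made 0.358.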